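5.0 d is long against the half-life of intermediate B, 0.33 d by step 3 with the whole third reagent counted, and the half-lives of substrate at the charged amounts are shorter still, 0.35 h by step 4 and 0.87 h by step 1, so I expect the clock to matter little and the yield to be made at a fork in the first hours.

substrate 10 mM; coupling partner 8.00 mM; second reagent 11.0 mM; third reagent 30.0 mM (fed, over 15 min); time 5.0 d

    substrate + coupling partner → intermediate A (k1 = 100 /M/h)
    second reagent + intermediate A → intermediate B (k2 = 580 /M/h)
    third reagent + intermediate B → target (k3 = 2.9 /M/h)
    substrate + second reagent → side product (k4 = 180 /M/h)

- the reaction counts as stopped when no species that holds the substrate changes by six tenths of a point or more over the second half of the time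
- run time (flask): 5.0 d

* the state of affairs at 5.0 d: stopped, and by what, or still going (the third reagent has run out first / all of the substrate has reacted / the coupling partner has run out first / it is still moving / the second reagent has run out first)
* share of the substrate used up at 5.0 d
* target at 5.0 d, in percent of the substrate charged
* amount of target if the flask were left three thousand times as long, in percent of the substrate charged

I follow one molecule of substrate. If it meets coupling partner, it goes on through the intermediates to target; if it meets second reagent, it becomes side product. Its chance of the first road is the fork share, the rate of step 1 divided by the summed rates of steps 1 and 4: the selectivity at that instant. The charges cap the target at 80.0%, with 8.00 mM of coupling partner against 10 mM of substrate. I assume intermediate A is taken up promptly, since the constant of step 2 is larger than that of step 1, so each substrate lost by either road costs one second reagent but costs coupling partner the share, which is below one, and second reagent falls faster than coupling partner. The share therefore rises as substrate is used, and I reckon it at the two ends and midway through the substrate: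

start: coupling partner 8.00 mM, second reagent 11.0 mM, share 28.8%

end: coupling partner at most 5.12 mM, second reagent 1.00 mM, share 74.0%

midway: coupling partner 6.56 mM, second reagent 6.00 mM, share 37.8%

So the yield lies between 28.8% and 74.0%, a ceiling lower than the cap, and I commit to the midway share, 37.8%.

The forecast says that all of the substrate has reacted, with 100% conversion, 38.3% target and 38.3% in the long run; of the end it says “The stop comes from substrate being used up”. Its yield stands inside my bracket, 0.50 percentage points above my figure.

The simulation says that all of the substrate has reacted, with 100% conversion, 37.9% target and 37.9% in the long run.

The neighbour flask charged with 2.5 mM of substrate, other charges held, starts at the same share, 28.8%. Midway it has coupling partner 7.64 mM and second reagent 9.75 mM, so its share is 30.3%, lower than the 37.8% of the first flask. That neighbour flask holds 69.9% side product and 30.1% target after 5.00 d.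

The constants used here are those of an exercise; the rest is arithmetic.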